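**Plan**

Labdane numbering is used throughout (decalin C1–C10, side chain C11–C16, C17 on C8, C18/C19 on C4, C20 on C10); the target is read as 6β,19-dihydroxy-3α-(3-methylbutanoyloxy)labda-8,13E-dien-15-oic acid, a trans-decalin with 10β-methyl and 5α-H.
Retrosynthesis: the ester and the C15 oxidation level are adjusted last, and the Δ8 olefin is traced to its Δ8(17) isomer. Ring B of that isomer is a 3-methylenecyclohexanol (C6 carbinol, C7 methylene, exocyclic C8=C17), the retron of a carbonyl-ene reaction, so C6–C7 is cut to a C6 aldehyde on C5 and an isopropenyl group (C7, C8, C17) on C9.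
That aldehyde is cut at C9–C10 by an oxy-Cope transform to a 1,5-dien-3-ol, which is cut at C6–C7 into a ring A enal (C1–C6, C10, C18–C20) and an E,E C10 allyl unit from geraniol (C7–C9, C11–C17).
Forward: ring A from (R)-carvone (two α′-alkylations, enol triflate, Criegee rearrangement, formylation); α-selective allylbarium addition; anionic oxy-Cope (C9–C10); ene closure of ring B (C6–C7); then olefin shift and functional-group endgame.
Stereochemistry: the carvone centre becomes C3 (isopropenyl to oxygen with retention) and directs C4 by anti alkylation; C4 and allylic strain set the C6 carbinol, which the chair oxy-Cope relays to the quaternary C10; C5 comes from enolate protonation, C6 from the ene transition state, and both E olefins from geraniol.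

Key step: step 14

**Route**

Step 1
Reactants: 1 (R)-(−)-carvone
Product: 3 (5R)-2,6-dimethyl-5-(prop-1-en-2-yl)cyclohex-2-en-1-one (6-methylcarvone; both C6 epimers), via carvone lithium dienolate 2 (not isolated)
Conditions: LiN(i-Pr)2, THF, −78 °C; MeI, −78 to 0 °C
Reagents that add atoms: iodomethane CI
Why: Kinetic α′-deprotonation of the cross-conjugated enone and SN2 methylation of the lithium enolate (enolate alkylation) occur at C6, and the new C6 centre, formed as an epimer mixture, is made planar again in step 2.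

Step 2
Reactants: 3 6-methylcarvone
Product: 5 (5S,6R)-6-(hydroxymethyl)-2,6-dimethyl-5-(prop-1-en-2-yl)cyclohex-2-en-1-one (CH2OH trans to isopropenyl), via lithium enolate 4 (not isolated)
Conditions: LiN(i-Pr)2, THF, −78 °C; gaseous CH2O (cracked paraformaldehyde), −78 °C; AcOH
Reagents that add atoms: formaldehyde C=O
Why: Aldol addition of the regenerated C6 enolate to monomeric formaldehyde should take place anti to the adjacent isopropenyl group, as is usual for 6-substituted carvone enolates, which places CH2OH trans to it and fixes the quaternary centre that becomes C4 (C19 β, C18 α).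

Step 3
Reactants: 5 hydroxymethyl ketone
Product: 6 (5S,6R)-6-[(tert-butyldiphenylsilyloxy)methyl]-2,6-dimethyl-5-(prop-1-en-2-yl)cyclohex-2-en-1-one
Conditions: t-BuPh2SiCl, imidazole, DMF, rt
Reagents that add atoms: tert-butyldiphenylsilyl chloride CC(C)(C)[Si](Cl)(c1ccccc1)c1ccccc1
Why: Silyl ether formation on the neopentyl primary alcohol blocks retro-aldol loss of formaldehyde and gives a group expected to survive every later step until the final fluoride treatment.

Step 4
Reactants: 6 silyl ether enone
Product: 8 (5S,6R)-6-[(tert-butyldiphenylsilyloxy)methyl]-2,6-dimethyl-5-(prop-1-en-2-yl)cyclohex-1-en-1-yl trifluoromethanesulfonate, via lithium enolate 7 (not isolated)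
Conditions: LiBH(s-Bu)3, THF, −78 °C; N-(5-chloro-2-pyridyl)triflimide (Comins' reagent), −78 to 0 °C
Reagents that add atoms: N-(5-chloropyridin-2-yl)bis(trifluoromethanesulfonyl)imide Clc1ccc(N(S(=O)(=O)C(F)(F)F)S(=O)(=O)C(F)(F)F)nc1
Why: Conjugate hydride reduction of the enone gives regiospecifically the tetrasubstituted C1=C2 enolate, which is O-triflated (enolate trapping) while the isolated isopropenyl group is untouched.

Step 5
Reactants: 8 enol triflate
Product: 11 (1R,2S)-2-[(tert-butyldiphenylsilyloxy)methyl]-2,4-dimethyl-3-(trifluoromethanesulfonyloxy)cyclohex-3-en-1-yl acetate, via methoxy hydroperoxide 9 (not isolated), via peracetate 10 (not isolated)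
Conditions: O3, CH2Cl2/MeOH, −78 °C; then Ac2O, Et3N, DMAP (cat.), 0 °C to rt
Reagents that add atoms: ozone [O-][O+]=O; methanol CO (held in 9 and 10 only); acetic anhydride CC(=O)OC(C)=O
Why: Ozone should cleave only the electron-rich isopropenyl olefin (the enol triflate is deactivated), and acetylation of the α-methoxy hydroperoxide triggers the Criegee rearrangement, in which the ring carbon migrates to oxygen with retention so that the carvone stereocentre becomes the 3α C–O centre.

Step 6
Reactants: 11 acetoxy enol triflate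
Product: 12 (5R,6S)-5-acetoxy-6-[(tert-butyldiphenylsilyloxy)methyl]-2,6-dimethylcyclohex-1-ene-1-carbaldehyde
Conditions: Pd(PPh3)4 (cat.), CO (1 atm), Bu3SnH (slow addition), LiCl, THF, 50 °C
Reagents that add atoms: carbon monoxide [C-]#[O+]
Why: Oxidative addition of the enol triflate to zerovalent palladium, CO insertion and hydride transfer from tin (Stille-type reductive carbonylation) convert the triflate into the conjugated aldehyde that supplies C6.

Step 7
Reactants: 12 acetoxy enal
Product: 13 (5R,6S)-6-[(tert-butyldiphenylsilyloxy)methyl]-5-hydroxy-2,6-dimethylcyclohex-1-ene-1-carbaldehyde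
Conditions: K2CO3 (cat.), MeOH, rt
Reagents that add atoms: none
Why: Base-catalysed transesterification removes the acetate, which would not survive the organobarium and KH steps, and the hydroxyl is separated from the carbonyl by a quaternary carbon so that neither elimination nor retro-aldol cleavage is open.

Step 8
Reactants: 13 hydroxy enal
Product: 14 (5R,6S)-6-[(tert-butyldiphenylsilyloxy)methyl]-2,6-dimethyl-5-(triethylsilyloxy)cyclohex-1-ene-1-carbaldehyde (ring A enal)
Conditions: Et3SiOTf, 2,6-lutidine, CH2Cl2, −78 °C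
Reagents that add atoms: triethylsilyl trifluoromethanesulfonate CC[Si](CC)(CC)OS(=O)(=O)C(F)(F)F
Why: The silyl triflate is needed for the hindered axial alcohol and gives a triethylsilyl ether that should tolerate organobarium, KH and Me2AlCl yet be cleaved by mild acid beside the tert-butyldiphenylsilyl ether.

Step 9
Reactants: 15 geraniol
Product: 16 geranyl tert-butyldimethylsilyl ether
Conditions: t-BuMe2SiCl, imidazole, CH2Cl2, rt
Reagents that add atoms: tert-butyldimethylsilyl chloride CC(C)(C)[Si](C)(C)Cl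
Why: Standard silylation protects the allylic alcohol that later becomes the C15 acid.

Step 10
Reactants: 16 geranyl silyl ether
Product: 17 (2E,6E)-8-(tert-butyldimethylsilyloxy)-2,6-dimethylocta-2,6-dien-1-ol
Conditions: SeO2 (cat.), t-BuOOH, salicylic acid (cat.), CH2Cl2, rt
Reagents that add atoms: tert-butyl hydroperoxide CC(C)(C)OO
Why: Catalytic SeO2 allylic oxidation (ene reaction then [2,3]-sigmatropic shift) is selective for the E-methyl of the more electron-rich distal trisubstituted olefin and gives the E allylic alcohol.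

Step 11
Reactants: 17 allylic alcohol
Product: 18 tert-butyl{[(2E,6E)-8-chloro-3,7-dimethylocta-2,6-dien-1-yl]oxy}dimethylsilane
Conditions: PPh3, CCl4, MeCN, rt
Reagents that add atoms: carbon tetrachloride ClC(Cl)(Cl)Cl
Why: Appel chlorination converts the primary allylic alcohol into the chloride under neutral conditions without allylic transposition or loss of the silyl ether.

Step 12
Reactants: 18 allylic chloride; 14 ring A enal
Product: 20 (6S)-15-(tert-butyldimethylsilyloxy)-19-(tert-butyldiphenylsilyloxy)-3α-(triethylsilyloxy)-9,10-seco-labda-5(10),8E,13E-trien-6-ol, via allylbarium chloride 19 (not isolated)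
Conditions: activated Ba (from BaI2 + 2 LiC12H10), THF, −78 °C; 18; then 14, −78 °C; H2O
Reagents that add atoms: none
Why: Allylbarium reagents add 1,2 to aldehydes at the unsubstituted α-carbon with retention of olefin geometry (α-selective carbonyl allylation), and attack on the s-trans enal anti to the pseudo-axial C4 CH2OSi group with the aldehyde hydrogen facing the C10 methyl should give the 6S carbinol.

Step 13
Reactants: 20 dienol
Product: 23 15-(tert-butyldimethylsilyloxy)-19-(tert-butyldiphenylsilyloxy)-3α-(triethylsilyloxy)-6,7-seco-labda-7,13E-dien-6-al (5α-H; 9α-H; 10β-methyl), via potassium alkoxide 21 (not isolated), via potassium enolate 22 (not isolated)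
Conditions: KH, 18-crown-6, THF, 0 °C to rt; AcOH, −78 °C
Reagents that add atoms: none
Why: Anionic oxy-Cope rearrangement through a chair on the α face (C6–H eclipsing the C10 methyl, alkoxide pseudo-equatorial, chain anti to the C4 CH2OSi group) forms C9–C10 and relays the C6 configuration to the quaternary C10, the E olefin places C11 equatorial at C9, and protonation of the enolate anti to the axial C19 and C20 groups gives the 5α-H aldehyde.

Step 14
Reactants: 23 seco aldehyde
Product: 24 15-(tert-butyldimethylsilyloxy)-19-(tert-butyldiphenylsilyloxy)-3α-(triethylsilyloxy)labda-8(17),13E-dien-6β-ol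
Conditions: Me2AlCl (2 equiv), CH2Cl2, −78 to −20 °C; aq. potassium sodium tartrate
Reagents that add atoms: none
Why: Me2AlCl complexes the C6 aldehyde, whose carbon is attacked by the terminal CH2 (C7) of the C8 isopropenyl group while a hydrogen of the C17 methyl passes to oxygen through a six-membered array, an asynchronous concerted carbonyl-ene reaction of type 2 (ene unit tethered through its central carbon), the closest known reaction type being the alkylaluminium-chloride-promoted cyclisation of 6-methylhept-6-enals to 3-methylenecyclohexanols. Ring B closes as a six-membered carbocycle through a chair-like transition state, exo with respect to the carbonyl (oxygen stays outside the ring) and with both ene carbons C7 and C8 becoming ring members. The only new stereocentre, C6, is controlled by the bicyclo[3.3.1]-like geometry of the hydrogen transfer, which requires the C–O bond to be axial and syn to C17, that is β on a ring B chair whose C5, C9 and C10 substituents are already held equatorial by the trans relationship set in step 13. The step needs chemoselectivity for the 1,1-disubstituted olefin over the trisubstituted C13=C14 olefin, secured because only the former reaches the aldehyde in a six-membered ring and develops tertiary cation character at C8. It also needs the hydrogen to come from C17 and not from C9, secured because the axial C9–H lies on the α face away from the axial oxygen, so the Δ8(17) olefin results and is moved into the ring in step 19.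

Step 15
Reactants: 24 ene product
Product: 25 19-(tert-butyldiphenylsilyloxy)labda-8(17),13E-diene-3α,6β,15-triol
Conditions: camphorsulfonic acid (cat.), MeOH/CH2Cl2, 0 °C
Reagents that add atoms: none
Why: Acid-catalysed methanolysis removes the triethylsilyl ether and the primary allylic tert-butyldimethylsilyl ether, while the far more acid-stable neopentyl tert-butyldiphenylsilyl ether should remain.

Step 16
Reactants: 25 triol
Product: 26 3α,6β-dihydroxy-19-(tert-butyldiphenylsilyloxy)labda-8(17),13E-dien-15-al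
Conditions: MnO2, CH2Cl2, rt
Reagents that add atoms: none
Why: MnO2 oxidises only the allylic primary alcohol, leaving the non-allylic secondary 3α- and 6β-hydroxyls and the E geometry untouched.

Step 17
Reactants: 26 dihydroxy enal
Product: 27 6β-hydroxy-3α-(3-methylbutanoyloxy)-19-(tert-butyldiphenylsilyloxy)labda-8(17),13E-dien-15-al
Conditions: (i-BuCO)2O, Et3N, DMAP (cat.), CH2Cl2, rt
Reagents that add atoms: 3-methylbutanoic anhydride CC(C)CC(=O)OC(=O)CC(C)C
Why: DMAP-catalysed acylation should occur at the axial 3α-hydroxyl, whereas the 6β-hydroxyl, flanked 1,3-diaxially by C20 and the C19 CH2OSi group, is expected to be inert, as 6β-alcohols of this type are.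

Step 18
Reactants: 27 ester enal
Product: 28 6β-hydroxy-3α-(3-methylbutanoyloxy)-19-(tert-butyldiphenylsilyloxy)labda-8(17),13E-dien-15-oic acid
Conditions: NaClO2, NaH2PO4, 2-methyl-2-butene, t-BuOH/H2O, rt
Reagents that add atoms: sodium chlorite [Na+].[O-]Cl=O
Why: Pinnick oxidation with a chlorine scavenger converts the enal into the E-enoic acid without touching the olefins, the ester or the silyl ether.

Step 19
Reactants: 28 Δ8(17) acid
Product: 29 6β-hydroxy-3α-(3-methylbutanoyloxy)-19-(tert-butyldiphenylsilyloxy)labda-8,13E-dien-15-oic acid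
Conditions: TsOH·H2O (cat.), benzene, 60 °C
Reagents that add atoms: none
Why: Reversible protonation of the exocyclic olefin gives the tertiary C8 cation, and loss of the axial C9 proton leads to the tetrasubstituted Δ8 olefin, the thermodynamically preferred isomer in 9-alkyl labdanes (acid-catalysed olefin isomerisation), while the conjugated C13 olefin is deactivated toward protonation and the C9 stereocentre is erased.

Step 20
Reactants: 29 silyl-protected acid
Product: 30 6β,19-dihydroxy-3α-(3-methylbutanoyloxy)labda-8,13E-dien-15-oic acid (target)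
Conditions: HF·pyridine, THF/pyridine, 0 °C to rt
Reagents that add atoms: none
Why: Fluoride-mediated cleavage of the silyl ether frees the C19 alcohol, and migration of the ester is excluded because the 3α oxygen and C19 are anti-periplanar.

**Compound list**

1 | (R)-(−)-carvone, (5R)-2-methyl-5-(prop-1-en-2-yl)cyclohex-2-en-1-one | CC1=CC[C@@H](C(C)=C)CC1=O | starting material
2 | lithium cross-conjugated dienolate of carvone (C1–OLi, C1=C6) | CC1=CC[C@@H](C(C)=C)C=C1O[Li] | intermediate
3 | (5R)-2,6-dimethyl-5-(prop-1-en-2-yl)cyclohex-2-en-1-one, mixture of C6 epimers (C6 left undefined) | CC1=CC[C@@H](C(C)=C)C(C)C1=O | intermediate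
4 | lithium enolate of 3 (C1–OLi, C1=C6) | CC1=CC[C@@H](C(C)=C)C(C)=C1O[Li] | intermediate
5 | (5S,6R)-6-(hydroxymethyl)-2,6-dimethyl-5-(prop-1-en-2-yl)cyclohex-2-en-1-one, CH2OH trans to isopropenyl | CC1=CC[C@@H](C(C)=C)[C@](C)(CO)C1=O | intermediate
6 | (5S,6R)-6-[(tert-butyldiphenylsilyloxy)methyl]-2,6-dimethyl-5-(prop-1-en-2-yl)cyclohex-2-en-1-one | CC1=CC[C@@H](C(C)=C)[C@](C)(CO[Si](c2ccccc2)(c2ccccc2)C(C)(C)C)C1=O | intermediate
7 | lithium enolate from conjugate reduction of 6 (C1–OLi, C1=C2) | CC1=C(O[Li])[C@@](C)(CO[Si](c2ccccc2)(c2ccccc2)C(C)(C)C)[C@H](C(C)=C)CC1 | intermediate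
8 | (5S,6R)-6-[(tert-butyldiphenylsilyloxy)methyl]-2,6-dimethyl-5-(prop-1-en-2-yl)cyclohex-1-en-1-yl trifluoromethanesulfonate | CC1=C(OS(=O)(=O)C(F)(F)F)[C@@](C)(CO[Si](c2ccccc2)(c2ccccc2)C(C)(C)C)[C@H](C(C)=C)CC1 | intermediate
9 | α-methoxy hydroperoxide from 8 (side chain C(CH3)(OCH3)OOH, epimers at that carbon) | CC1=C(OS(=O)(=O)C(F)(F)F)[C@@](C)(CO[Si](c2ccccc2)(c2ccccc2)C(C)(C)C)[C@H](C(C)(OC)OO)CC1 | intermediate
10 | peracetate of 9 | CC1=C(OS(=O)(=O)C(F)(F)F)[C@@](C)(CO[Si](c2ccccc2)(c2ccccc2)C(C)(C)C)[C@H](C(C)(OC)OOC(C)=O)CC1 | intermediate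
11 | (1R,2S)-2-[(tert-butyldiphenylsilyloxy)methyl]-2,4-dimethyl-3-(trifluoromethanesulfonyloxy)cyclohex-3-en-1-yl acetate | CC1=C(OS(=O)(=O)C(F)(F)F)[C@@](C)(CO[Si](c2ccccc2)(c2ccccc2)C(C)(C)C)[C@H](OC(C)=O)CC1 | intermediate
12 | (5R,6S)-5-acetoxy-6-[(tert-butyldiphenylsilyloxy)methyl]-2,6-dimethylcyclohex-1-ene-1-carbaldehyde | CC1=C(C=O)[C@@](C)(CO[Si](c2ccccc2)(c2ccccc2)C(C)(C)C)[C@H](OC(C)=O)CC1 | intermediate
13 | (5R,6S)-6-[(tert-butyldiphenylsilyloxy)methyl]-5-hydroxy-2,6-dimethylcyclohex-1-ene-1-carbaldehyde | CC1=C(C=O)[C@@](C)(CO[Si](c2ccccc2)(c2ccccc2)C(C)(C)C)[C@H](O)CC1 | intermediate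
14 | (5R,6S)-6-[(tert-butyldiphenylsilyloxy)methyl]-2,6-dimethyl-5-(triethylsilyloxy)cyclohex-1-ene-1-carbaldehyde (ring A enal) | CC1=C(C=O)[C@@](C)(CO[Si](c2ccccc2)(c2ccccc2)C(C)(C)C)[C@H](O[Si](CC)(CC)CC)CC1 | intermediate
15 | geraniol, (2E)-3,7-dimethylocta-2,6-dien-1-ol | CC(C)=CCC/C(C)=C/CO | starting material
16 | geranyl tert-butyldimethylsilyl ether | CC(C)=CCC/C(C)=C/CO[Si](C)(C)C(C)(C)C | intermediate
17 | (2E,6E)-8-(tert-butyldimethylsilyloxy)-2,6-dimethylocta-2,6-dien-1-ol | OC/C(C)=C/CC/C(C)=C/CO[Si](C)(C)C(C)(C)C | intermediate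
18 | tert-butyl{[(2E,6E)-8-chloro-3,7-dimethylocta-2,6-dien-1-yl]oxy}dimethylsilane | ClC/C(C)=C/CC/C(C)=C/CO[Si](C)(C)C(C)(C)C | intermediate
19 | allylbarium chloride from 18 (Ba on the former CH2Cl carbon) | Cl[Ba]C/C(C)=C/CC/C(C)=C/CO[Si](C)(C)C(C)(C)C | intermediate
20 | (6S)-15-(tert-butyldimethylsilyloxy)-19-(tert-butyldiphenylsilyloxy)-3α-(triethylsilyloxy)-9,10-seco-labda-5(10),8E,13E-trien-6-ol | CC1=C([C@@H](O)C/C(C)=C/CC/C(C)=C/CO[Si](C)(C)C(C)(C)C)[C@@](C)(CO[Si](c2ccccc2)(c2ccccc2)C(C)(C)C)[C@H](O[Si](CC)(CC)CC)CC1 | intermediate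
21 | potassium alkoxide of 20 | CC1=C([C@@H](O[K])C/C(C)=C/CC/C(C)=C/CO[Si](C)(C)C(C)(C)C)[C@@](C)(CO[Si](c2ccccc2)(c2ccccc2)C(C)(C)C)[C@H](O[Si](CC)(CC)CC)CC1 | intermediate
22 | potassium enolate of 23 (C5=C6–OK, geometry not defined) | C=C(C)[C@H](CC/C(C)=C/CO[Si](C)(C)C(C)(C)C)[C@@]1(C)CC[C@@H](O[Si](CC)(CC)CC)[C@](C)(CO[Si](c2ccccc2)(c2ccccc2)C(C)(C)C)C1=CO[K] | intermediate
23 | 15-(tert-butyldimethylsilyloxy)-19-(tert-butyldiphenylsilyloxy)-3α-(triethylsilyloxy)-6,7-seco-labda-7,13E-dien-6-al (5α-H, 9α-H, 10β-methyl) | C=C(C)[C@H](CC/C(C)=C/CO[Si](C)(C)C(C)(C)C)[C@@]1(C)CC[C@@H](O[Si](CC)(CC)CC)[C@](C)(CO[Si](c2ccccc2)(c2ccccc2)C(C)(C)C)[C@@H]1C=O | intermediate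
24 | 15-(tert-butyldimethylsilyloxy)-19-(tert-butyldiphenylsilyloxy)-3α-(triethylsilyloxy)labda-8(17),13E-dien-6β-ol | C=C1[C@H](CC/C(C)=C/CO[Si](C)(C)C(C)(C)C)[C@@]2(C)CC[C@@H](O[Si](CC)(CC)CC)[C@](C)(CO[Si](c3ccccc3)(c3ccccc3)C(C)(C)C)[C@@H]2[C@H](O)C1 | intermediate
25 | 19-(tert-butyldiphenylsilyloxy)labda-8(17),13E-diene-3α,6β,15-triol | C=C1[C@H](CC/C(C)=C/CO)[C@@]2(C)CC[C@@H](O)[C@](C)(CO[Si](c3ccccc3)(c3ccccc3)C(C)(C)C)[C@@H]2[C@H](O)C1 | intermediate
26 | 3α,6β-dihydroxy-19-(tert-butyldiphenylsilyloxy)labda-8(17),13E-dien-15-al | C=C1[C@H](CC/C(C)=C/C=O)[C@@]2(C)CC[C@@H](O)[C@](C)(CO[Si](c3ccccc3)(c3ccccc3)C(C)(C)C)[C@@H]2[C@H](O)C1 | intermediate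
27 | 6β-hydroxy-3α-(3-methylbutanoyloxy)-19-(tert-butyldiphenylsilyloxy)labda-8(17),13E-dien-15-al | C=C1[C@H](CC/C(C)=C/C=O)[C@@]2(C)CC[C@@H](OC(=O)CC(C)C)[C@](C)(CO[Si](c3ccccc3)(c3ccccc3)C(C)(C)C)[C@@H]2[C@H](O)C1 | intermediate
28 | 6β-hydroxy-3α-(3-methylbutanoyloxy)-19-(tert-butyldiphenylsilyloxy)labda-8(17),13E-dien-15-oic acid | C=C1[C@H](CC/C(C)=C/C(=O)O)[C@@]2(C)CC[C@@H](OC(=O)CC(C)C)[C@](C)(CO[Si](c3ccccc3)(c3ccccc3)C(C)(C)C)[C@@H]2[C@H](O)C1 | intermediate
29 | 6β-hydroxy-3α-(3-methylbutanoyloxy)-19-(tert-butyldiphenylsilyloxy)labda-8,13E-dien-15-oic acid | CC1=C(CC/C(C)=C/C(=O)O)[C@@]2(C)CC[C@@H](OC(=O)CC(C)C)[C@](C)(CO[Si](c3ccccc3)(c3ccccc3)C(C)(C)C)[C@@H]2[C@H](O)C1 | intermediate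
30 | 6β,19-dihydroxy-3α-(3-methylbutanoyloxy)labda-8,13E-dien-15-oic acid | CC1=C(CC/C(C)=C/C(=O)O)[C@@]2(C)CC[C@@H](OC(=O)CC(C)C)[C@](C)(CO)[C@@H]2[C@H](O)C1 | target

**Step count and risks**

Total step count: 20. Longest linear sequence: 17 steps (steps 1–8 and 12–20); the C10 allyl fragment is made separately in steps 9–11.

Steps most likely to fail:

Step 13. The alkoxide may fragment heterolytically into enal and allyl anion and recombine in the [1,3] sense or on the wrong face of the ring A olefin, which would scramble the C9–C10 connectivity and the C10 configuration. Fallback: set out from 20 and rearrange without the alkoxide. Silylation with N-(trimethylsilyl)imidazole gives the trimethylsilyl ether of 20, F1. Heating F1 in degassed o-dichlorobenzene at about 200 °C (sealed tube, trace of Et3N) should effect the neutral, concerted siloxy-Cope rearrangement through the same chair to the trimethylsilyl enol ether of 23, F2. K2CO3 in MeOH then cleaves only the enol silane and equilibrates C5 to the equatorial aldehyde, which brings the route back at 23.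

Step 14. Facial control at the complexed carbonyl may be lost, because the required axial oxygen is flanked by the axial C19 and C20 groups and a boat-like or stepwise pathway giving the equatorial alcohol can compete. Fallback: set out from 23, run the closure without regard to C6 (Me2AlCl or SnCl4) and carry the 6α-epimer of 24, F3, or the epimer mixture forward. Dess–Martin oxidation gives the 19-, 15- and 3-silylated labda-8(17),13E-dien-6-one, F4. Reduction with NaBH4/CeCl3·7H2O in MeOH at −78 °C should deliver hydride from the open α face, as with 6-oxo steroids and labdanes, and the route is rejoined at 24.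

Step 19. Proton loss from the C8 cation may be unselective (Δ7 isomer), or prolonged exposure to acid may open cationic side reactions such as retro-Prins cleavage of ring B. Fallback: set out from 28 and separate protonation from elimination. HCl gas in CH2Cl2 at −40 °C should add across the exocyclic olefin only, giving the tertiary 8-chloro-6β-hydroxy-3α-(3-methylbutanoyloxy)-19-(tert-butyldiphenylsilyloxy)labd-13E-en-15-oic acid, F5 (C8 epimers). Dehydrochlorination with LiBr/Li2CO3 in DMF at 100 °C, which favours the most substituted olefin, then leads to 29.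

Further compounds
F1 | step 13 | trimethylsilyl ether of 20 (6S) | CC1=C([C@@H](O[Si](C)(C)C)C/C(C)=C/CC/C(C)=C/CO[Si](C)(C)C(C)(C)C)[C@@](C)(CO[Si](c2ccccc2)(c2ccccc2)C(C)(C)C)[C@H](O[Si](CC)(CC)CC)CC1
F2 | step 13 | trimethylsilyl enol ether of 23 (C5=C6–OSiMe3, geometry not defined) | C=C(C)[C@H](CC/C(C)=C/CO[Si](C)(C)C(C)(C)C)[C@@]1(C)CC[C@@H](O[Si](CC)(CC)CC)[C@](C)(CO[Si](c2ccccc2)(c2ccccc2)C(C)(C)C)C1=CO[Si](C)(C)C
F3 | step 14 | 15-(tert-butyldimethylsilyloxy)-19-(tert-butyldiphenylsilyloxy)-3α-(triethylsilyloxy)labda-8(17),13E-dien-6α-ol | C=C1[C@H](CC/C(C)=C/CO[Si](C)(C)C(C)(C)C)[C@@]2(C)CC[C@@H](O[Si](CC)(CC)CC)[C@](C)(CO[Si](c3ccccc3)(c3ccccc3)C(C)(C)C)[C@@H]2[C@@H](O)C1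
F4 | step 14 | 15-(tert-butyldimethylsilyloxy)-19-(tert-butyldiphenylsilyloxy)-3α-(triethylsilyloxy)labda-8(17),13E-dien-6-one | C=C1[C@H](CC/C(C)=C/CO[Si](C)(C)C(C)(C)C)[C@@]2(C)CC[C@@H](O[Si](CC)(CC)CC)[C@](C)(CO[Si](c3ccccc3)(c3ccccc3)C(C)(C)C)[C@@H]2C(=O)C1
F5 | step 19 | 8-chloro-6β-hydroxy-3α-(3-methylbutanoyloxy)-19-(tert-butyldiphenylsilyloxy)labd-13E-en-15-oic acid (C8 left undefined) | CC1(Cl)[C@H](CC/C(C)=C/C(=O)O)[C@@]2(C)CC[C@@H](OC(=O)CC(C)C)[C@](C)(CO[Si](c3ccccc3)(c3ccccc3)C(C)(C)C)[C@@H]2[C@H](O)C1
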